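**Plan**

Labels: the upper chroman carries the fused ring A (C4a to C8a) and has ring B on C3. The central aryl ring D bears the lower chroman at D1, OH at D2, OMe at D4 and the upper C4 at D5.
Cuts, in retrosynthetic order: the four O-benzyl groups; the saturation of the lower C3=C4 and the D1–C3(lower) bond (Suzuki–Miyaura); upper C4–C4a (pyran closure); upper O1–C2 (Mitsunobu); upper C3–C4 (enolate alkylation).
Enabling feature: the upper C4 sits on D5, para to the hydroxyl on D2. A C4 methylene can therefore be oxidised through that phenol to a ring D para-quinone methide, whose exocyclic carbon lies within six-ring reach of C4a, the ring A carbon ortho to O1 and para to the C7 oxygen.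
Forward order: a ring B arylacetyl imide and a ring D benzylic bromide are joined (C3–C4). Reduction and etherification attach ring A. Anodic oxidation closes the upper pyran. The preformed lower chromene ring is then coupled at D1 and saturated, and hydrogenolysis ends the route.
Stereochemistry: upper C3 (R) comes from an Evans alkylation with the (R)-auxiliary, upper C4 (S) from C3 through the trans-selective ring closure, and lower C3 (R) from catalyst-controlled iridium hydrogenation.

Key step: step 13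

Assumption: in step 19 the ThrePHOX antipode used is the one that gives (3R)-isoflavans from simple 3-aryl-2H-chromenes, and the distant upper stereocentres are taken not to override catalyst control.

**Step 1**
Reactants: 1 4-hydroxy-2-methoxybenzaldehyde
Product: 2 5-bromo-4-hydroxy-2-methoxybenzaldehyde
Conditions: Br2 (1.0 equiv), AcOH/CH2Cl2, 0 °C
Reagents that add atoms: bromine, BrBr
Why: Electrophilic aromatic bromination should go to C5 (the future D1), which is ortho to the hydroxyl, para to the methoxy group and far less crowded than C3 between the two oxygens.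

**Step 2**
Reactants: 2 5-bromo-4-hydroxy-2-methoxybenzaldehyde
Product: 3 5-bromo-2-methoxy-4-(methoxymethoxy)benzaldehyde
Conditions: MOMCl, iPr2NEt, CH2Cl2, 0 °C to rt
Reagents that add atoms: chloromethyl methyl ether, COCCl
Why: O-Alkylation of the acidic phenol installs a MOM acetal, the one ring D mask that can later be removed with acid beside benzyl ethers and the aryl bromide.

**Step 3**
Reactants: 3 5-bromo-2-methoxy-4-(methoxymethoxy)benzaldehyde
Product: 4 [5-bromo-2-methoxy-4-(methoxymethoxy)phenyl]methanol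
Conditions: NaBH4, MeOH, 0 °C
Reagents that add atoms: none
Why: Borohydride reduction of an aromatic aldehyde leaves the aryl bromide and the acetal untouched.

**Step 4**
Reactants: 4 [5-bromo-2-methoxy-4-(methoxymethoxy)phenyl]methanol
Product: 5 1-bromo-5-(bromomethyl)-4-methoxy-2-(methoxymethoxy)benzene
Conditions: CBr4, PPh3, CH2Cl2, 0 °C; used at once
Reagents that add atoms: carbon tetrabromide, BrC(Br)(Br)Br
Why: The Appel bromination is neutral, so the acid-labile MOM ether survives, and the electron-rich benzylic bromide is carried forward without chromatography.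

**Step 5**
Reactants: 6 1-(2-hydroxy-4-methoxyphenyl)ethan-1-one (paeonol)
Product: 7 1-[2-(benzyloxy)-4-methoxyphenyl]ethan-1-one
Conditions: BnBr, K2CO3, DMF, 70 °C
Reagents that add atoms: benzyl bromide, BrCc1ccccc1
Why: Williamson benzylation of the hydrogen-bonded ortho phenol needs only warm DMF and puts the final-step protecting group on ring B.

**Step 6**
Reactants: 7 1-[2-(benzyloxy)-4-methoxyphenyl]ethan-1-one
Product: 8 2-[2-(benzyloxy)-4-methoxyphenyl]-1-(morpholin-4-yl)ethane-1-thione
Conditions: S8, morpholine, 130 °C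
Reagents that add atoms: morpholine, C1COCCN1; sulfur, S1SSSSSSS1
Why: The Willgerodt–Kindler reaction moves the oxidised carbon to the chain terminus and is a long-used way from alkoxyacetophenones to arylacetic acid derivatives that aryl benzyl ethers tolerate.

**Step 7**
Reactants: 8 2-[2-(benzyloxy)-4-methoxyphenyl]-1-(morpholin-4-yl)ethane-1-thione
Product: 9 [2-(benzyloxy)-4-methoxyphenyl]acetic acid
Conditions: NaOH, EtOH/H2O, reflux; then aq HCl
Reagents that add atoms: sodium hydroxide, [Na+].[OH-]; water, O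
Why: Alkaline hydrolysis of the thioamide gives the carboxylate, and the aryl ethers are inert to hydroxide.

**Step 8**
Reactants: 9 [2-(benzyloxy)-4-methoxyphenyl]acetic acid; 10 (4R)-4-benzyl-1,3-oxazolidin-2-one
Product: 12 (4R)-4-benzyl-3-{[2-(benzyloxy)-4-methoxyphenyl]acetyl}-1,3-oxazolidin-2-one, via mixed pivalic anhydride 11 (not isolated)
Conditions: PivCl, Et3N, THF, −20 °C; then LiCl, 10, −20 °C to rt
Reagents that add atoms: pivaloyl chloride, CC(C)(C)C(=O)Cl (its acyl group stays only in 11)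
Why: N-Acylation of the Evans auxiliary through the mixed anhydride under LiCl/Et3N conditions attacks the less hindered arylacetyl carbonyl and needs no strong base.

**Step 9**
Reactants: 12 (4R)-4-benzyl-3-{[2-(benzyloxy)-4-methoxyphenyl]acetyl}-1,3-oxazolidin-2-one; 5 1-bromo-5-(bromomethyl)-4-methoxy-2-(methoxymethoxy)benzene
Product: 14 (4R)-4-benzyl-3-{(2R)-2-[2-(benzyloxy)-4-methoxyphenyl]-3-[5-bromo-2-methoxy-4-(methoxymethoxy)phenyl]propanoyl}-1,3-oxazolidin-2-one, via sodium Z-enolate 13 (not isolated)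
Conditions: NaN(SiMe3)2, THF, −78 °C; then 5, −78 to −30 °C
Reagents that add atoms: sodium bis(trimethylsilyl)amide, C[Si](C)(C)[N-][Si](C)(C)C.[Na+] (its sodium stays only in 13)
Why: In this Evans asymmetric alkylation the benzyl group of the (R)-auxiliary shields one face of the chelated Z-enolate 13, so the benzylic bromide enters from the other face, forms the C3–C4 bond and sets the future upper C3 as (R).

**Step 10**
Reactants: 14 (4R)-4-benzyl-3-{(2R)-2-[2-(benzyloxy)-4-methoxyphenyl]-3-[5-bromo-2-methoxy-4-(methoxymethoxy)phenyl]propanoyl}-1,3-oxazolidin-2-one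
Product: 15 (2R)-2-[2-(benzyloxy)-4-methoxyphenyl]-3-[5-bromo-2-methoxy-4-(methoxymethoxy)phenyl]propan-1-ol
Conditions: LiBH4, MeOH, THF, 0 °C
Reagents that add atoms: none
Why: Reductive cleavage of the imide with LiBH4 gives the primary alcohol and returns the auxiliary without enolising the aryl-bearing stereocentre or touching the aryl bromide.

**Step 11**
Reactants: 15 (2R)-2-[2-(benzyloxy)-4-methoxyphenyl]-3-[5-bromo-2-methoxy-4-(methoxymethoxy)phenyl]propan-1-ol; 16 3-(benzyloxy)phenol
Product: 17 1-{(2R)-3-[3-(benzyloxy)phenoxy]-2-[2-(benzyloxy)-4-methoxyphenyl]propyl}-5-bromo-2-methoxy-4-(methoxymethoxy)benzene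
Conditions: PPh3, DIAD, THF, 0 °C to rt
Reagents that add atoms: none
Why: Mitsunobu etherification of the primary alcohol forms the O1–C2 bond at a carbon that is not stereogenic, and with the ring D phenol masked only 16 can act as the nucleophile.

**Step 12**
Reactants: 17 1-{(2R)-3-[3-(benzyloxy)phenoxy]-2-[2-(benzyloxy)-4-methoxyphenyl]propyl}-5-bromo-2-methoxy-4-(methoxymethoxy)benzene
Product: 18 4-{(2R)-3-[3-(benzyloxy)phenoxy]-2-[2-(benzyloxy)-4-methoxyphenyl]propyl}-2-bromo-5-methoxyphenol
Conditions: HCl (cat.), MeOH/THF, 50 °C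
Reagents that add atoms: none
Why: Acid-catalysed acetal exchange passes the MOM carbon to methanol and frees the ring D hydroxyl as the only phenol, while benzyl and alkyl aryl ethers are stable to dilute acid.

**Step 13**
Reactants: 18 4-{(2R)-3-[3-(benzyloxy)phenoxy]-2-[2-(benzyloxy)-4-methoxyphenyl]propyl}-2-bromo-5-methoxyphenol
Product: 20 4-{(3R,4S)-7-(benzyloxy)-3-[2-(benzyloxy)-4-methoxyphenyl]chroman-4-yl}-2-bromo-5-methoxyphenol, via ring D para-quinone methide 19 (not isolated)
Conditions: graphite anode, Pt cathode, undivided cell, Bu4NPF6 (0.1 M), 2,6-lutidine (2 equiv), HFIP/CH2Cl2 4:1, 2 mM, 0 °C, 1 mA cm−2, 2 F mol−1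
Reagents that add atoms: none
Why: Proposed new method: at the anode the lutidine-hydrogen-bonded phenol of 18, its only free OH and its most easily oxidised group, gives up two electrons and the phenolic proton, the resulting phenoxenium ion drops one proton of the para C4 methylene to give para-quinone methide 19, and HFIP hydrogen bonding to the dienone oxygen makes the exocyclic C4 electrophilic enough for C4a of ring A to add in a 1,6 Friedel–Crafts sense, after which proton loss rearomatises rings A and D while protons are reduced to hydrogen at the cathode. The closest known reaction types are the anodic benzylic functionalisation of para-alkylphenols by way of quinone methides and the acid- or HFIP-promoted Friedel–Crafts addition of electron-rich arenes to separately prepared para-quinone methides, and what is new is their union in one intramolecular electrolysis. The pyran closes in the 6-exo-trig mode because the C4=D5 bond that is consumed lies outside the new six-membered ring. The new C4 stereocentre is controlled by C3: in the half-chair transition state ring B sits pseudo-equatorial and the flat ring D dienone turns away from it, so C4a reaches the face that leads to the (3R,4S)-trans chroman, which is also the more stable isomer if the addition is reversible. The step needs chemoselective oxidation (secured by the single free phenol and by working at the foot of its wave), regioselective attack on ring A (the carbon ortho to O1 and para to the benzyloxy group is favoured over the crowded carbon between the two oxygens), no radical coupling (D1 is blocked by bromine, D3 is flanked by OH and OMe, and the solution is dilute) and a ring closure that outruns loss of the C3 proton from 19 (secured by the close, very nucleophilic C4a and the weak, hindered base). Further oxidation of 20 is held back by passing only two faradays per mole and by allylic strain with the D4 methoxy group, which keeps the C4–H bond of 20 near the ring D plane and so slows its loss.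

**Step 14**
Reactants: 20 4-{(3R,4S)-7-(benzyloxy)-3-[2-(benzyloxy)-4-methoxyphenyl]chroman-4-yl}-2-bromo-5-methoxyphenol
Product: 21 (3R,4S)-7-(benzyloxy)-4-[4-(benzyloxy)-5-bromo-2-methoxyphenyl]-3-[2-(benzyloxy)-4-methoxyphenyl]chroman
Conditions: BnBr, K2CO3, DMF, rt
Reagents that add atoms: benzyl bromide, BrCc1ccccc1
Why: Williamson benzylation masks the ring D phenol, so that it can neither add to the later isoflavene under the acidic iridium hydrogenation nor be re-oxidised, and the group leaves with the other benzyl ethers.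

**Step 15**
Reactants: 22 4-(benzyloxy)-2-hydroxybenzaldehyde; 23 triphenyl(vinyl)phosphonium bromide
Product: 25 7-(benzyloxy)-2H-chromene, via phosphorus ylide 24 (not isolated)
Conditions: NaH, DMF, 0 °C; then 23, 60 °C
Reagents that add atoms: none
Why: In the Schweizer reaction the phenoxide adds to the vinylphosphonium salt and the resulting ylide 24 closes the lower pyran by intramolecular Wittig olefination, which fixes the 7-oxygenation pattern without regioisomers.

**Step 16**
Reactants: 25 7-(benzyloxy)-2H-chromene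
Product: 27 7-(benzyloxy)-3-bromo-2H-chromene, via trans-3,4-dibromochroman 26 (not isolated)
Conditions: Br2, CH2Cl2, −78 °C; then DBU, −78 °C to rt
Reagents that add atoms: bromine, BrBr
Why: Bromine adds to the electron-rich styrene-type C3=C4 bond faster than it substitutes the ring, and the C4 bromide of 26, activated by the para benzyloxy group, ionises so readily that base-assisted loss of H3 (an E1-like dehydrobromination) leaves the vinylic C3 bromide.

**Step 17**
Reactants: 27 7-(benzyloxy)-3-bromo-2H-chromene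
Product: 28 2-[7-(benzyloxy)-2H-chromen-3-yl]-4,4,5,5-tetramethyl-1,3,2-dioxaborolane
Conditions: B2pin2, Pd(dppf)Cl2 (3 mol %), KOAc, 1,4-dioxane, 80 °C
Reagents that add atoms: bis(pinacolato)diboron, CC1(C)OB(OC1(C)C)B1OC(C)(C)C(C)(C)O1
Why: Miyaura borylation of a cyclic alkenyl bromide is routine and the weak acetate base keeps homocoupling low.

**Step 18**
Reactants: 21 (3R,4S)-7-(benzyloxy)-4-[4-(benzyloxy)-5-bromo-2-methoxyphenyl]-3-[2-(benzyloxy)-4-methoxyphenyl]chroman; 28 2-[7-(benzyloxy)-2H-chromen-3-yl]-4,4,5,5-tetramethyl-1,3,2-dioxaborolane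
Product: 29 (3R,4S)-7-(benzyloxy)-4-{4-(benzyloxy)-5-[7-(benzyloxy)-2H-chromen-3-yl]-2-methoxyphenyl}-3-[2-(benzyloxy)-4-methoxyphenyl]chroman
Conditions: Pd(OAc)2 (5 mol %), SPhos (10 mol %), K3PO4, toluene/H2O, 90 °C
Reagents that add atoms: none
Why: Suzuki–Miyaura coupling forms the D1–C3(lower) bond, the bulky electron-rich biarylphosphine easing oxidative addition of the electron-rich, singly ortho-substituted aryl bromide to zerovalent palladium.

**Step 19**
Reactants: 29 (3R,4S)-7-(benzyloxy)-4-{4-(benzyloxy)-5-[7-(benzyloxy)-2H-chromen-3-yl]-2-methoxyphenyl}-3-[2-(benzyloxy)-4-methoxyphenyl]chroman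
Product: 30 (3R,4S)-7-(benzyloxy)-4-{4-(benzyloxy)-5-[(3R)-7-(benzyloxy)chroman-3-yl]-2-methoxyphenyl}-3-[2-(benzyloxy)-4-methoxyphenyl]chroman
Conditions: [Ir(cod)(ThrePHOX)]BArF (2 mol %; ThrePHOX = threonine-derived phosphinite–oxazoline, BArF = tetrakis[3,5-bis(trifluoromethyl)phenyl]borate), H2 (50 bar), CH2Cl2, rt
Reagents that add atoms: none
Why: Iridium P,N-catalysed asymmetric hydrogenation of unfunctionalised trisubstituted olefins is established for 3-aryl-2H-chromenes, the chiral ligand picks the olefin face and sets lower C3 as (R), and the homogeneous catalyst does not cleave benzyl ethers.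

**Step 20**
Reactants: 30 (3R,4S)-7-(benzyloxy)-4-{4-(benzyloxy)-5-[(3R)-7-(benzyloxy)chroman-3-yl]-2-methoxyphenyl}-3-[2-(benzyloxy)-4-methoxyphenyl]chroman
Product: 31 (3R,4S)-4-{4-hydroxy-5-[(3R)-7-hydroxychroman-3-yl]-2-methoxyphenyl}-3-(2-hydroxy-4-methoxyphenyl)chroman-7-ol (CNP0152030.2)
Conditions: H2 (1 atm), Pd/C (10 %), EtOAc/MeOH, rt
Reagents that add atoms: none
Why: Heterogeneous hydrogenolysis removes the four aryl benzyl ethers, while the pyran C2–O1 bonds are not benzylic and the three stereocentres carry no leaving group, so nothing else changes.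

**Compound list**

1 | 4-hydroxy-2-methoxybenzaldehyde | COc1cc(O)ccc1C=O | starting material
2 | 5-bromo-4-hydroxy-2-methoxybenzaldehyde | COc1cc(O)c(Br)cc1C=O | intermediate
3 | 5-bromo-2-methoxy-4-(methoxymethoxy)benzaldehyde | COCOc1cc(OC)c(C=O)cc1Br | intermediate
4 | [5-bromo-2-methoxy-4-(methoxymethoxy)phenyl]methanol | COCOc1cc(OC)c(CO)cc1Br | intermediate
5 | 1-bromo-5-(bromomethyl)-4-methoxy-2-(methoxymethoxy)benzene | COCOc1cc(OC)c(CBr)cc1Br | intermediate
6 | 1-(2-hydroxy-4-methoxyphenyl)ethan-1-one (paeonol) | CC(=O)c1ccc(OC)cc1O | starting material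
7 | 1-[2-(benzyloxy)-4-methoxyphenyl]ethan-1-one | CC(=O)c1ccc(OC)cc1OCc1ccccc1 | intermediate
8 | 2-[2-(benzyloxy)-4-methoxyphenyl]-1-(morpholin-4-yl)ethane-1-thione | COc1ccc(CC(=S)N2CCOCC2)c(OCc2ccccc2)c1 | intermediate
9 | [2-(benzyloxy)-4-methoxyphenyl]acetic acid | COc1ccc(CC(=O)O)c(OCc2ccccc2)c1 | intermediate
10 | (4R)-4-benzyl-1,3-oxazolidin-2-one | O=C1N[C@H](Cc2ccccc2)CO1 | starting material
11 | [2-(benzyloxy)-4-methoxyphenyl]acetic pivalic anhydride (not isolated) | COc1ccc(CC(=O)OC(=O)C(C)(C)C)c(OCc2ccccc2)c1 | intermediate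
12 | (4R)-4-benzyl-3-{[2-(benzyloxy)-4-methoxyphenyl]acetyl}-1,3-oxazolidin-2-one | COc1ccc(CC(=O)N2C(=O)OC[C@H]2Cc2ccccc2)c(OCc2ccccc2)c1 | intermediate
13 | sodium (Z)-enolate of 12 (not isolated) | COc1ccc(/C=C(\[O-])N2C(=O)OC[C@H]2Cc2ccccc2)c(OCc2ccccc2)c1.[Na+] | intermediate
14 | (4R)-4-benzyl-3-{(2R)-2-[2-(benzyloxy)-4-methoxyphenyl]-3-[5-bromo-2-methoxy-4-(methoxymethoxy)phenyl]propanoyl}-1,3-oxazolidin-2-one | COc1ccc([C@@H](Cc2cc(Br)c(OCOC)cc2OC)C(=O)N2C(=O)OC[C@H]2Cc2ccccc2)c(OCc2ccccc2)c1 | intermediate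
15 | (2R)-2-[2-(benzyloxy)-4-methoxyphenyl]-3-[5-bromo-2-methoxy-4-(methoxymethoxy)phenyl]propan-1-ol | COc1ccc([C@@H](Cc2cc(Br)c(OCOC)cc2OC)CO)c(OCc2ccccc2)c1 | intermediate
16 | 3-(benzyloxy)phenol | Oc1cccc(OCc2ccccc2)c1 | starting material
17 | 1-{(2R)-3-[3-(benzyloxy)phenoxy]-2-[2-(benzyloxy)-4-methoxyphenyl]propyl}-5-bromo-2-methoxy-4-(methoxymethoxy)benzene | COc1ccc([C@@H](Cc2cc(Br)c(OCOC)cc2OC)COc2cccc(OCc3ccccc3)c2)c(OCc2ccccc2)c1 | intermediate
18 | 4-{(2R)-3-[3-(benzyloxy)phenoxy]-2-[2-(benzyloxy)-4-methoxyphenyl]propyl}-2-bromo-5-methoxyphenol | COc1ccc([C@@H](Cc2cc(Br)c(O)cc2OC)COc2cccc(OCc3ccccc3)c2)c(OCc2ccccc2)c1 | intermediate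
19 | 4-{(E,2R)-3-[3-(benzyloxy)phenoxy]-2-[2-(benzyloxy)-4-methoxyphenyl]propylidene}-2-bromo-5-methoxycyclohexa-2,5-dien-1-one (ring D para-quinone methide, not isolated) | COc1ccc([C@@H](/C=C2\C=C(Br)C(=O)C=C2OC)COc2cccc(OCc3ccccc3)c2)c(OCc2ccccc2)c1 | intermediate
20 | 4-{(3R,4S)-7-(benzyloxy)-3-[2-(benzyloxy)-4-methoxyphenyl]chroman-4-yl}-2-bromo-5-methoxyphenol | COc1ccc([C@@H]2COc3cc(OCc4ccccc4)ccc3[C@H]2c2cc(Br)c(O)cc2OC)c(OCc2ccccc2)c1 | intermediate
21 | (3R,4S)-7-(benzyloxy)-4-[4-(benzyloxy)-5-bromo-2-methoxyphenyl]-3-[2-(benzyloxy)-4-methoxyphenyl]chroman | COc1ccc([C@@H]2COc3cc(OCc4ccccc4)ccc3[C@H]2c2cc(Br)c(OCc3ccccc3)cc2OC)c(OCc2ccccc2)c1 | intermediate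
22 | 4-(benzyloxy)-2-hydroxybenzaldehyde | O=Cc1ccc(OCc2ccccc2)cc1O | starting material
23 | triphenyl(vinyl)phosphonium bromide | C=C[P+](c1ccccc1)(c1ccccc1)c1ccccc1.[Br-] | starting material
24 | {2-[5-(benzyloxy)-2-formylphenoxy]ethylidene}triphenylphosphorane (not isolated) | O=Cc1ccc(OCc2ccccc2)cc1OCC=P(c1ccccc1)(c1ccccc1)c1ccccc1 | intermediate
25 | 7-(benzyloxy)-2H-chromene | C1=Cc2ccc(OCc3ccccc3)cc2OC1 | intermediate
26 | trans-7-(benzyloxy)-3,4-dibromochroman (racemic, one enantiomer drawn, not isolated) | Br[C@@H]1COc2cc(OCc3ccccc3)ccc2[C@H]1Br | intermediate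
27 | 7-(benzyloxy)-3-bromo-2H-chromene | BrC1=Cc2ccc(OCc3ccccc3)cc2OC1 | intermediate
28 | 2-[7-(benzyloxy)-2H-chromen-3-yl]-4,4,5,5-tetramethyl-1,3,2-dioxaborolane | CC1(C)OB(C2=Cc3ccc(OCc4ccccc4)cc3OC2)OC1(C)C | intermediate
29 | (3R,4S)-7-(benzyloxy)-4-{4-(benzyloxy)-5-[7-(benzyloxy)-2H-chromen-3-yl]-2-methoxyphenyl}-3-[2-(benzyloxy)-4-methoxyphenyl]chroman | COc1ccc([C@@H]2COc3cc(OCc4ccccc4)ccc3[C@H]2c2cc(C3=Cc4ccc(OCc5ccccc5)cc4OC3)c(OCc3ccccc3)cc2OC)c(OCc2ccccc2)c1 | intermediate
30 | (3R,4S)-7-(benzyloxy)-4-{4-(benzyloxy)-5-[(3R)-7-(benzyloxy)chroman-3-yl]-2-methoxyphenyl}-3-[2-(benzyloxy)-4-methoxyphenyl]chroman | COc1ccc([C@@H]2COc3cc(OCc4ccccc4)ccc3[C@H]2c2cc([C@@H]3COc4cc(OCc5ccccc5)ccc4C3)c(OCc3ccccc3)cc2OC)c(OCc2ccccc2)c1 | intermediate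
31 | (3R,4S)-4-{4-hydroxy-5-[(3R)-7-hydroxychroman-3-yl]-2-methoxyphenyl}-3-(2-hydroxy-4-methoxyphenyl)chroman-7-ol | COc1ccc([C@@H]2COc3cc(O)ccc3[C@H]2c2cc([C@@H]3COc4cc(O)ccc4C3)c(O)cc2OC)c(O)c1 | target

**Step count**

Total step count: 20.
Longest linear sequence: 13 steps (5 to 14, then 18 to 20). The ring D branch 1 to 4 joins at step 9 and gives an equally long line. The lower-unit branch 15 to 17 joins at step 18.

**Steps most likely to fail**

**Step 13.**
- What may go wrong:
  - further oxidation of the product at its doubly benzylic C4–H;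
  - competing electron loss from the dialkoxy rings A and B;
  - phenoxyl radical coupling with fouling of the anode;
  - proton loss from C3 of the quinone methide (drift to a stilbene), which would erode the C3 configuration.
- Fallback: this avoids any C–H oxidation by carrying an oxygen on C4 from the aldehyde stage. It sets out from acid 9 and aldehyde 3 and comes back at 20.
  - Acid 9 is coupled (PivCl, Et3N, LiCl, THF) to commercial (4S)-4-benzyl-1,3-oxazolidin-2-one to give (4S)-4-benzyl-3-{[2-(benzyloxy)-4-methoxyphenyl]acetyl}-1,3-oxazolidin-2-one F1. The auxiliary is the antipode of 10 because the non-chelated boron aldol uses the enolate face opposite to that used by the chelated sodium enolate.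
  - Bu2BOTf, iPr2NEt, CH2Cl2, −78 °C, then 3 and an H2O2 work-up should give the Evans syn aldol (4S)-4-benzyl-3-{(2S,3S)-2-[2-(benzyloxy)-4-methoxyphenyl]-3-[5-bromo-2-methoxy-4-(methoxymethoxy)phenyl]-3-hydroxypropanoyl}-1,3-oxazolidin-2-one F2.
  - LiBH4 removes the auxiliary and gives (1S,2R)-2-[2-(benzyloxy)-4-methoxyphenyl]-1-[5-bromo-2-methoxy-4-(methoxymethoxy)phenyl]propane-1,3-diol F3.
  - A Mitsunobu reaction with 16 at the primary hydroxyl gives (1S,2R)-3-[3-(benzyloxy)phenoxy]-2-[2-(benzyloxy)-4-methoxyphenyl]-1-[5-bromo-2-methoxy-4-(methoxymethoxy)phenyl]propan-1-ol F4.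
  - BF3·OEt2 in CH2Cl2 at −40 °C ionises the benzylic alcohol to the ring D-stabilised cation. The well-known Friedel–Crafts cyclodehydration then closes the same C4–C4a bond, trans to ring B, to give (3R,4S)-7-(benzyloxy)-3-[2-(benzyloxy)-4-methoxyphenyl]-4-[5-bromo-2-methoxy-4-(methoxymethoxy)phenyl]chroman F5.
  - HCl in MeOH/THF removes the MOM group and delivers 20.

**Step 19.**
- What may go wrong: slow turnover and poor facial selectivity, because the olefin carries an ortho-benzyloxy aryl group with a very large substituent, and acid-induced double-bond migration on the catalyst.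
- Fallback: this moves the stereochemical decision from an olefin to a ketone. It sets out from 29 and comes back at 30.
  - BH3·THF followed by NaOH/H2O2 places a hydroxyl on the lower C4 and gives 7-(benzyloxy)-3-{2-(benzyloxy)-5-[(3R,4S)-7-(benzyloxy)-3-[2-(benzyloxy)-4-methoxyphenyl]chroman-4-yl]-4-methoxyphenyl}chroman-4-ol F6 as both 3,4-trans isomers of the lower unit.
  - Dess–Martin periodinane gives 7-(benzyloxy)-3-{2-(benzyloxy)-5-[(3R,4S)-7-(benzyloxy)-3-[2-(benzyloxy)-4-methoxyphenyl]chroman-4-yl]-4-methoxyphenyl}chroman-4-one F7, whose lower C3 epimerises freely.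
  - Noyori–Ikariya transfer hydrogenation with dynamic kinetic resolution (RuCl(p-cymene)[(R,R)-TsDPEN], HCO2H/Et3N) should funnel both epimers into the cis alcohol (3R,4R)-7-(benzyloxy)-3-{2-(benzyloxy)-5-[(3R,4S)-7-(benzyloxy)-3-[2-(benzyloxy)-4-methoxyphenyl]chroman-4-yl]-4-methoxyphenyl}chroman-4-ol F8.
  - Ionic deoxygenation (Et3SiH, TFA, CH2Cl2, −20 °C) through the cation stabilised by the para benzyloxy group gives 30.

**Step 9.**
- What may go wrong: ionisation and self-condensation of the very electron-rich benzylic bromide before it meets the stabilised, sluggish arylacetyl enolate, and partial epimerisation of the acidic aryl-bearing centre by excess base.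
- Fallback: this drops both the bromide and the auxiliary. It sets out from aldehyde 3 and acid 9 and comes back at 15.
  - A Perkin-type condensation (Ac2O, Et3N, 110 °C) gives (E)-2-[2-(benzyloxy)-4-methoxyphenyl]-3-[5-bromo-2-methoxy-4-(methoxymethoxy)phenyl]prop-2-enoic acid F9.
  - Carboxylate-directed asymmetric hydrogenation follows, with [Ir(cod)(SIPHOX)]BArF (spiro phosphine–oxazoline ligand, the antipode chosen for the R acid), H2 (6 bar), Et3N, MeOH. This reaction type is known for 2,3-diarylacrylic acids and gives (2R)-2-[2-(benzyloxy)-4-methoxyphenyl]-3-[5-bromo-2-methoxy-4-(methoxymethoxy)phenyl]propanoic acid F10.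
  - BH3·THF reduces the acid to 15 without touching the aryl bromide or the acetal.

**Further compounds**

F1 | step 13 | (4S)-4-benzyl-3-{[2-(benzyloxy)-4-methoxyphenyl]acetyl}-1,3-oxazolidin-2-one | COc1ccc(CC(=O)N2C(=O)OC[C@@H]2Cc2ccccc2)c(OCc2ccccc2)c1
F2 | step 13 | (4S)-4-benzyl-3-{(2S,3S)-2-[2-(benzyloxy)-4-methoxyphenyl]-3-[5-bromo-2-methoxy-4-(methoxymethoxy)phenyl]-3-hydroxypropanoyl}-1,3-oxazolidin-2-one | COc1ccc([C@@H]([C@H](O)c2cc(Br)c(OCOC)cc2OC)C(=O)N2C(=O)OC[C@@H]2Cc2ccccc2)c(OCc2ccccc2)c1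
F3 | step 13 | (1S,2R)-2-[2-(benzyloxy)-4-methoxyphenyl]-1-[5-bromo-2-methoxy-4-(methoxymethoxy)phenyl]propane-1,3-diol | COc1ccc([C@@H]([C@H](O)c2cc(Br)c(OCOC)cc2OC)CO)c(OCc2ccccc2)c1
F4 | step 13 | (1S,2R)-3-[3-(benzyloxy)phenoxy]-2-[2-(benzyloxy)-4-methoxyphenyl]-1-[5-bromo-2-methoxy-4-(methoxymethoxy)phenyl]propan-1-ol | COc1ccc([C@@H]([C@H](O)c2cc(Br)c(OCOC)cc2OC)COc2cccc(OCc3ccccc3)c2)c(OCc2ccccc2)c1
F5 | step 13 | (3R,4S)-7-(benzyloxy)-3-[2-(benzyloxy)-4-methoxyphenyl]-4-[5-bromo-2-methoxy-4-(methoxymethoxy)phenyl]chroman | COc1ccc([C@@H]2COc3cc(OCc4ccccc4)ccc3[C@H]2c2cc(Br)c(OCOC)cc2OC)c(OCc2ccccc2)c1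
F6 | step 19 | 7-(benzyloxy)-3-{2-(benzyloxy)-5-[(3R,4S)-7-(benzyloxy)-3-[2-(benzyloxy)-4-methoxyphenyl]chroman-4-yl]-4-methoxyphenyl}chroman-4-ol (both 3,4-trans isomers of the lower unit) | COc1ccc([C@@H]2COc3cc(OCc4ccccc4)ccc3[C@H]2c2cc(C3COc4cc(OCc5ccccc5)ccc4C3O)c(OCc3ccccc3)cc2OC)c(OCc2ccccc2)c1
F7 | step 19 | 7-(benzyloxy)-3-{2-(benzyloxy)-5-[(3R,4S)-7-(benzyloxy)-3-[2-(benzyloxy)-4-methoxyphenyl]chroman-4-yl]-4-methoxyphenyl}chroman-4-one (epimers at lower C3) | COc1ccc([C@@H]2COc3cc(OCc4ccccc4)ccc3[C@H]2c2cc(C3COc4cc(OCc5ccccc5)ccc4C3=O)c(OCc3ccccc3)cc2OC)c(OCc2ccccc2)c1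
F8 | step 19 | (3R,4R)-7-(benzyloxy)-3-{2-(benzyloxy)-5-[(3R,4S)-7-(benzyloxy)-3-[2-(benzyloxy)-4-methoxyphenyl]chroman-4-yl]-4-methoxyphenyl}chroman-4-ol | COc1ccc([C@@H]2COc3cc(OCc4ccccc4)ccc3[C@H]2c2cc([C@@H]3COc4cc(OCc5ccccc5)ccc4[C@@H]3O)c(OCc3ccccc3)cc2OC)c(OCc2ccccc2)c1
F9 | step 9 | (E)-2-[2-(benzyloxy)-4-methoxyphenyl]-3-[5-bromo-2-methoxy-4-(methoxymethoxy)phenyl]prop-2-enoic acid | COc1ccc(/C(C(=O)O)=C\c2cc(Br)c(OCOC)cc2OC)c(OCc2ccccc2)c1
F10 | step 9 | (2R)-2-[2-(benzyloxy)-4-methoxyphenyl]-3-[5-bromo-2-methoxy-4-(methoxymethoxy)phenyl]propanoic acid | COc1ccc([C@@H](Cc2cc(Br)c(OCOC)cc2OC)C(=O)O)c(OCc2ccccc2)c1
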